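The numbers in the tables were computed from invented constants; the scatter is artificial.

At early times the noon run already reads lower in L than the autumn run: noon has L 70% and D 26% at 0.833 h, while autumn has L 79% and D 13% at 0.667 h, which is sooner. Autumn ends with L 94% and D 0% at 2.50 h, while noon reads L 82% and D 16% at 2.00 h.

| flask | D | X | remark | time |
|---|---|---|---|---|
| noon | 0.52 M | 0.78 M | the very flask that is asked about, followed so far |  |
| autumn | 0.26 M | 0.78 M | run made earlier |  |
| flask | 0.52 M | 0.780 M |  | 6.0 h |

- noon (time / h: L / %, D / %): 0.250: 44, 49; 0.833: 70, 26; 1.33: 72, 12; 2.00: 82, 16; 3.00: 77, 6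
- autumn (time / h: L / %, D / %): 0.200: 46, 48; 0.667: 79, 13; 1.00: 87, 8; 1.50: 93, 4; 2.50: 94, 0

(readings scatter by 2 percentage points)

- the earlier runs were read with a standard deviation of 2 percentage points

1. amount of L in percent of the D charged, at 40 min, 2.0 h, 4.0 h and 6.0 h

My own reckoning supposes that D leaks away at second order in D while it goes to L at first order in D, with X taken as steady. The fraction of charged D that becomes L is then the logarithm of one plus r, divided by r. For small r the lost fraction is half of r, so autumn's ending gives 0.120. This r, the rate of loss over the rate to L at the charge, is the inverse of a selectivity factor, and the ending it comes from carries a scatter of 2 points.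

It scales as D charge over X charge, so the noon flask has twice autumn's value, 0.240, and L heads for 89.6%.

Is one number enough? Taking the D read at 0.250 h, r gives L 43.3% against 44% read. At 3.00 h it gives 83.7% against 77%, so that reading stands well off. And r ties L to D, not to the clock.

The forecast says 64%, 79%, 80% and 79%, “a plateau near 80, perhaps slightly declining”, and my ending is higher.

The flask gives 64.5%, 79.1%, 84.5% and 86.3%: it matches the forecast through 2.0 h, then keeps climbing.

    X + J ⇌ G, settled at all times (K = 14.9 M⁻¹)
    D + X → J + L (k = 0.00144 M⁻¹ s⁻¹)
    2 D → E (k = 1.58 × 10⁻⁴ M⁻¹ s⁻¹)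
    X ⇌ Q (K = 0.130, k = 9.65 × 10⁻⁶ s⁻¹)

The path from two D to E is the main reason L stops short of the charge: the same flask without that path gives 95.9% at 6.0 h instead of 86.3%, a difference of 9.6 points, while r put the loss at 10 points. With half the X, r becomes 0.480 and reads 81.7%, but that flask gives 58.4%.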